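**Assumption:** "spiculoic acid B" is taken to mean exactly the given SMILES, i.e. the trans-fused (1R,3aR,4R,5S,7aS) acid; indene numbering is used for the bicycle.

## Retrosynthetic overview

1. 19 ⇒ alkenyl triflate 12 + (E)-3-iodo-2-methylacrylic acid 16: a one-pot borylation/Suzuki union at C3–C3a gives pentaenoic acid 18, which is never isolated.
2. 18 closes the cyclohexene (C4–C5, C3a–C7a) and the cyclopentene in the same operation and sets C3a, C4, C5 and C7a; no ring exists before this step.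
3. 12 ⇒ tetraenone 10 by catalytic asymmetric conjugate methylation (C1 stereocentre) with O-triflation of the Z-enolate (geometry of the future C2=C3 ring alkene).
4. 10 ⇒ trienoate 6 ⇒ enyne 2 + EtMgBr + ethyl pent-2-ynoate 3 by two syn-carbocuprations; 2 ⇒ cinnamaldehyde 1.
5. 16 ⇒ diethyl methylmalonate 13 + iodoform 14.

## Route

**Step 1**
Reactants: 1 trans-cinnamaldehyde
Product: 2 [(E)-but-1-en-3-yn-1-yl]benzene
Conditions: TMSCHN2, LDA, THF, −78 °C → rt
Reagents that add atoms: (trimethylsilyl)diazomethane, C[Si](C)(C)C=[N+]=[N-]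
Why: Colvin (Shioiri) homologation, in which lithiated TMS-diazomethane adds to the aldehyde, loses Me3SiOLi and N2, and the alkylidene carbene undergoes a 1,2-H shift to the terminal alkyne without touching the (E)-styryl alkene.

**Step 2**
Reactants: 2 [(E)-but-1-en-3-yn-1-yl]benzene; 3 ethyl pent-2-ynoate
Product: 6 ethyl (2E,4E,6E)-3,5-diethyl-7-phenylhepta-2,4,6-trienoate, via dienylcopper 4 (not isolated), via α-cuprio trienoate 5 (not isolated)
Conditions: EtMgBr, CuBr·SMe2, Et2O/Me2S, −45 → −25 °C; then 3, −78 → −40 °C; NH4Cl (aq), −78 °C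
Reagents that add atoms: ethylmagnesium bromide, CC[Mg]Br
Why: Normant syn-carbocupration puts Et on the internal and Cu on the terminal alkyne carbon of 2, and a second syn-carbocupration (conjugate addition) of ynoate 3 followed by low-temperature protonation with retention fixes both new trisubstituted alkenes as E.

**Step 3**
Reactants: 6 ethyl (2E,4E,6E)-3,5-diethyl-7-phenylhepta-2,4,6-trienoate
Product: 7 (2E,4E,6E)-3,5-diethyl-7-phenylhepta-2,4,6-trien-1-ol
Conditions: DIBAL-H, CH2Cl2, −78 °C; Rochelle salt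
Reagents that add atoms: none
Why: DIBAL-H 1,2-reduction of the conjugated ester to the allylic alcohol, which leaves the triene geometry unchanged.

**Step 4**
Reactants: 7 (2E,4E,6E)-3,5-diethyl-7-phenylhepta-2,4,6-trien-1-ol; 8 diethyl (2-oxobutyl)phosphonate
Product: 10 (4E,6E,8E,10E)-7,9-diethyl-11-phenylundeca-4,6,8,10-tetraen-3-one, via trienal 9 (not isolated)
Conditions: MnO2, LiOH·H2O, 4 Å MS, THF, reflux
Reagents that add atoms: none
Why: Tandem oxidation–olefination (Taylor), in which MnO2 oxidises only the allylic alcohol and the Horner–Wadsworth–Emmons anion of 8 traps trienal 9 at once as the (E)-enone.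

**Step 5**
Reactants: 10 (4E,6E,8E,10E)-7,9-diethyl-11-phenylundeca-4,6,8,10-tetraen-3-one
Product: 12 (3Z,5S,6E,8E,10E)-7,9-diethyl-5-methyl-11-phenylundeca-3,6,8,10-tetraen-3-yl trifluoromethanesulfonate, via magnesium Z-enolate 11 (not isolated)
Conditions: MeMgBr, CuBr·SMe2 (5 mol %), (S,Rp)-Josiphos (6 mol %), t-BuOMe, −75 °C; then Comins' reagent, THF/DMPU, −75 → 0 °C
Reagents that add atoms: methylmagnesium bromide, C[Mg]Br; Comins' reagent, FC(F)(F)S(=O)(=O)N(c1ccc(Cl)cn1)S(=O)(=O)C(F)(F)F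
Why: Cu/Josiphos-catalysed asymmetric conjugate addition of MeMgBr (Feringa type) sets C5 as S by Si-face delivery (the ligand antipode that gives this sense is used; both are commercial; 1,6- and 1,8-addition are blocked because C7 and C9 are fully substituted), and the s-cis-derived Z-enolate 11 is O-triflated in situ, which fixes the position and Z geometry of the future ring alkene.

**Step 6**
Reactants: 13 diethyl methylmalonate; 14 iodoform
Product: 15 diethyl 2-(diiodomethyl)-2-methylpropanedioate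
Conditions: NaH, Et2O, reflux
Reagents that add atoms: none
Why: C-alkylation of the sodium malonate by iodoform installs the CHI2 group on the quaternary carbon.

**Step 7**
Reactants: 15 diethyl 2-(diiodomethyl)-2-methylpropanedioate
Product: 16 (2E)-3-iodo-2-methylprop-2-enoic acid
Conditions: KOH, EtOH/H2O, reflux; then HCl (aq)
Reagents that add atoms: potassium hydroxide, [K+].[OH-]
Why: Saponification followed by decarboxylative elimination of iodide (Grob-type fragmentation) gives the (E)-iodoacrylic acid selectively.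

**Step 8 (key step)**
Reactants: 12 (3Z,5S,6E,8E,10E)-7,9-diethyl-5-methyl-11-phenylundeca-3,6,8,10-tetraen-3-yl trifluoromethanesulfonate; 16 (2E)-3-iodo-2-methylprop-2-enoic acid
Product: 19 spiculoic acid B [(1R,3aR,4R,5S,7aS)-3,5,7-triethyl-1,4-dimethyl-5-[(E)-2-phenylethenyl]-3a,4,5,7a-tetrahydro-1H-indene-4-carboxylic acid], via alkenyl boronate 17 (not isolated), via pentaenoic acid 18 (not isolated)
Conditions: B2pin2, PdCl2(PPh3)2/PPh3 (3 mol %), KOPh, PhMe, 50 °C; then 16, K3PO4, dioxane/H2O, 60 °C; then KH2PO4 (aq), 90 °C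
Reagents that add atoms: none
Why: Miyaura borylation and Suzuki–Miyaura coupling, both with retention at sp2 carbon, give the (2E,4Z,6S)-pentaenoic acid 18, whose intramolecular Diels–Alder reaction (C7–C10 diene, C2=C3 dienophile, CO2H-endo trans-fused transition state, diene face fixed by A1,3 strain between the C6 substituents and the C8 ethyl group) forms both rings and sets C3a, C4, C5 and C7a, giving the free acid directly so that no hindered ester has to be cleaved.

## Compound list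

1 | trans-cinnamaldehyde | O=C/C=C/c1ccccc1 | starting material
2 | [(E)-but-1-en-3-yn-1-yl]benzene | C#C/C=C/c1ccccc1 | intermediate
3 | ethyl pent-2-ynoate | CCC#CC(=O)OCC | starting material
4 | [(1E,3E)-2-ethyl-4-phenylbuta-1,3-dien-1-yl]copper | [Cu]/C=C(CC)/C=C/c1ccccc1 | intermediate
5 | ethyl (2Z,4E,6E)-2-cuprio-3,5-diethyl-7-phenylhepta-2,4,6-trienoate | CCOC(=O)/C([Cu])=C(CC)/C=C(CC)/C=C/c1ccccc1 | intermediate
6 | ethyl (2E,4E,6E)-3,5-diethyl-7-phenylhepta-2,4,6-trienoate | CCOC(=O)/C=C(CC)/C=C(CC)/C=C/c1ccccc1 | intermediate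
7 | (2E,4E,6E)-3,5-diethyl-7-phenylhepta-2,4,6-trien-1-ol | OC/C=C(CC)/C=C(CC)/C=C/c1ccccc1 | intermediate
8 | diethyl (2-oxobutyl)phosphonate | CCC(=O)CP(=O)(OCC)OCC | starting material
9 | (2E,4E,6E)-3,5-diethyl-7-phenylhepta-2,4,6-trienal | O=C/C=C(CC)/C=C(CC)/C=C/c1ccccc1 | intermediate
10 | (4E,6E,8E,10E)-7,9-diethyl-11-phenylundeca-4,6,8,10-tetraen-3-one | CCC(=O)/C=C/C=C(CC)/C=C(CC)/C=C/c1ccccc1 | intermediate
11 | bromomagnesium (3Z,5S,6E,8E,10E)-7,9-diethyl-5-methyl-11-phenylundeca-3,6,8,10-tetraen-3-olate | CC/C(O[Mg]Br)=C/[C@@H](C)/C=C(CC)/C=C(CC)/C=C/c1ccccc1 | intermediate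
12 | (3Z,5S,6E,8E,10E)-7,9-diethyl-5-methyl-11-phenylundeca-3,6,8,10-tetraen-3-yl trifluoromethanesulfonate | CC/C(OS(=O)(=O)C(F)(F)F)=C/[C@@H](C)/C=C(CC)/C=C(CC)/C=C/c1ccccc1 | intermediate
13 | diethyl methylmalonate | CCOC(=O)C(C)C(=O)OCC | starting material
14 | iodoform | IC(I)I | starting material
15 | diethyl 2-(diiodomethyl)-2-methylpropanedioate | CCOC(=O)C(C)(C(I)I)C(=O)OCC | intermediate
16 | (2E)-3-iodo-2-methylprop-2-enoic acid | OC(=O)/C(C)=C/I | intermediate
17 | 2-[(3E,5R,6E,8E,10E)-7,9-diethyl-5-methyl-11-phenylundeca-3,6,8,10-tetraen-3-yl]-4,4,5,5-tetramethyl-1,3,2-dioxaborolane (boron cis to C5) | CC/C(B1OC(C)(C)C(C)(C)O1)=C/[C@@H](C)/C=C(CC)/C=C(CC)/C=C/c1ccccc1 | intermediate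
18 | (2E,4Z,6S,7E,9E,11E)-4,8,10-triethyl-2,6-dimethyl-12-phenyldodeca-2,4,7,9,11-pentaenoic acid | OC(=O)/C(C)=C/C(CC)=C\[C@@H](C)/C=C(CC)/C=C(CC)/C=C/c1ccccc1 | intermediate
19 | spiculoic acid B, (1R,3aR,4R,5S,7aS)-3,5,7-triethyl-1,4-dimethyl-5-[(E)-2-phenylethenyl]-3a,4,5,7a-tetrahydro-1H-indene-4-carboxylic acid | CCC1=C[C@@](/C=C/c2ccccc2)(CC)[C@](C)(C(=O)O)[C@H]2C(CC)=C[C@@H](C)[C@H]12 | target

## Step count and risks

Total steps: 8. Longest linear sequence: 6 (1 → 2 → 6 → 7 → 10 → 12 → 19).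

**Step 8 (borylation/coupling/bicyclisation).** The carboxylic acid may be too weak a dienophile, or the endo/exo ratio may be poor. The fallback sets out from 12 and 16 and comes back at 19. Acid 16 is reduced with LiAlH4 to (2E)-3-iodo-2-methylprop-2-en-1-ol F4. Boronate 17, made from 12 as before, is coupled with F4 to give (2E,4Z,6S,7E,9E,11E)-4,8,10-triethyl-2,6-dimethyl-12-phenyldodeca-2,4,7,9,11-pentaen-1-ol F5. MnO2 oxidation gives (2E,4Z,6S,7E,9E,11E)-4,8,10-triethyl-2,6-dimethyl-12-phenyldodeca-2,4,7,9,11-pentaenal F6. A Me2AlCl-promoted intramolecular Diels–Alder reaction at −78 to −20 °C, where the chelated enal is strongly endo-selective, gives (1R,3aR,4R,5S,7aS)-3,5,7-triethyl-1,4-dimethyl-5-[(E)-2-phenylethenyl]-3a,4,5,7a-tetrahydro-1H-indene-4-carbaldehyde F7. Pinnick oxidation of F7 gives 19.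

**Step 5 (asymmetric conjugate methylation with enolate triflation).** The ee, the 1,4-selectivity on the polyenone, the enolate Z/E ratio and the O-triflation of a magnesium enolate are all uncertain. The fallback sets out from 10 and comes back at 12, and separates the creation of the stereocentre from the enolate capture. Cu(I)/phosphoramidite-catalysed addition of Me3Al with TMSOTf capture gives trimethyl{[(3Z,5S,6E,8E,10E)-7,9-diethyl-5-methyl-11-phenylundeca-3,6,8,10-tetraen-3-yl]oxy}silane F3. F3 is isolated, assayed for ee and Z/E, and enriched if needed. MeLi then regenerates the lithium enolate with retention of geometry, and Comins' reagent gives 12.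

**Step 2 (double carbocupration).** The alkenylcopper–MgBr2 species 4 may be too sluggish towards the β-substituted ynoate, or the α-cuprio ester 5 may scramble geometry through the allenolate. The fallback sets out from 2 and 3 and comes back at 6, replacing the conjugate addition by a cross-coupling. The dienylcopper 4 is quenched with iodine to give [(1E,3E)-3-ethyl-4-iodobuta-1,3-dien-1-yl]benzene F1. Separately, copper-catalysed syn-hydroboration of 3 (CuCl/Xantphos, NaOt-Bu, B2pin2, MeOH) gives ethyl (2Z)-3-(4,4,5,5-tetramethyl-1,3,2-dioxaborolan-2-yl)pent-2-enoate F2. Suzuki–Miyaura coupling of F1 with F2, with retention at both sp2 carbons, gives 6.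

## Further compounds

F1 | step 2 | [(1E,3E)-3-ethyl-4-iodobuta-1,3-dien-1-yl]benzene | I/C=C(CC)/C=C/c1ccccc1
F2 | step 2 | ethyl (2Z)-3-(4,4,5,5-tetramethyl-1,3,2-dioxaborolan-2-yl)pent-2-enoate | CCOC(=O)/C=C(\CC)B1OC(C)(C)C(C)(C)O1
F3 | step 5 | trimethyl{[(3Z,5S,6E,8E,10E)-7,9-diethyl-5-methyl-11-phenylundeca-3,6,8,10-tetraen-3-yl]oxy}silane | CC/C(O[Si](C)(C)C)=C/[C@@H](C)/C=C(CC)/C=C(CC)/C=C/c1ccccc1
F4 | step 8 | (2E)-3-iodo-2-methylprop-2-en-1-ol | OC/C(C)=C/I
F5 | step 8 | (2E,4Z,6S,7E,9E,11E)-4,8,10-triethyl-2,6-dimethyl-12-phenyldodeca-2,4,7,9,11-pentaen-1-ol | OC/C(C)=C/C(CC)=C\[C@@H](C)/C=C(CC)/C=C(CC)/C=C/c1ccccc1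
F6 | step 8 | (2E,4Z,6S,7E,9E,11E)-4,8,10-triethyl-2,6-dimethyl-12-phenyldodeca-2,4,7,9,11-pentaenal | O=C/C(C)=C/C(CC)=C\[C@@H](C)/C=C(CC)/C=C(CC)/C=C/c1ccccc1
F7 | step 8 | (1R,3aR,4R,5S,7aS)-3,5,7-triethyl-1,4-dimethyl-5-[(E)-2-phenylethenyl]-3a,4,5,7a-tetrahydro-1H-indene-4-carbaldehyde | CCC1=C[C@@](/C=C/c2ccccc2)(CC)[C@](C)(C=O)[C@H]2C(CC)=C[C@@H](C)[C@H]12
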